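Assumption: sacculatane (drimane) numbering C1–C12 of the target is used for every intermediate (α = face of 5‑H, β = face of the C10 methyl group), and alkynes 6 and 14 are taken as catalogue chemicals.

**Retrosynthetic overview**
- Ring B is closed last. C7=C8 comes from a phosphine-triggered intramolecular Wittig reaction of an ene-dial with the C7 aldehyde, which also sets C9. The prenyl terminus comes from cross metathesis of a vinyl group.
- The 1α-OH comes from equatorial hydride attack on a C1 ketone.
- Ring A and C3, C4, C5 and C10 come from one chloriranium-initiated cyclisation of an acyclic silyl ether, ended by a 1,2-alkenyl (semipinacol) shift from C1 to C10.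
- The (R)-tertiary carbinol comes from an enone and an alkenylzinc by asymmetric 1,2-addition. The enone comes from a β,γ-unsaturated aldehyde and a vinyllithium.
- The building blocks have three to eight heavy atoms. Rings are formed in the order A, then B.

**Step 1**
Reactants: 1 hex-5-en-1-yne; 2 oxirane
Product: 4 (E)-4-methylocta-3,7-dien-1-ol, via alkenyldimethylalane 3 (not isolated)
Conditions: AlMe3 (2 equiv), Cp2ZrCl2 (20 mol %), CH2Cl2, 0 °C to rt; n-BuLi, THF, −78 °C; 2, −78 °C to rt; aq. HCl
Reagents that add atoms: trimethylaluminium, C[Al](C)C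
Why: Zirconium-catalysed Negishi carboalumination adds CH3 and Al syn to the alkyne only (the terminal alkene is much slower), and the derived alanate opens oxirane with retention, which fixes the E C3=C4 alkene that later decides the C3/C4 relationship.

**Step 2**
Reactants: 4 (E)-4-methylocta-3,7-dien-1-ol
Product: 5 (E)-4-methylocta-3,7-dienal
Conditions: Dess–Martin periodinane, CH2Cl2, 0 °C, used at once
Reagents that add atoms: none
Why: Dess–Martin oxidation is near neutral, so the β,γ-unsaturated aldehyde forms without the C3=C4 alkene moving into conjugation.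

**Step 3**
Reactants: 6 3,3-dimethoxyprop-1-yne; 7 trimethyl orthoformate
Product: 9 1,1,4,4-tetramethoxybut-2-yne, via alkynylmagnesium bromide 8 (not isolated)
Conditions: EtMgBr, THF, 0 °C to rt; 7, toluene, 100 °C; H2O
Reagents that add atoms: none
Why: The alkynyl Grignard reagent displaces one methoxy group of the orthoester (Bodroux–Chichibabin-type acetal synthesis) and gives a symmetrical alkyne that carries C11, C9, C8 and C12 at the aldehyde level.

**Step 4**
Reactants: 9 1,1,4,4-tetramethoxybut-2-yne
Product: 10 (E)-tributyl(1,1,4,4-tetramethoxybut-2-en-2-yl)stannane (acetal groups cis)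
Conditions: Bu3SnH, Pd(PPh3)4 (2 mol %), THF, 0 °C
Reagents that add atoms: tributyltin hydride, CCCC[SnH](CCCC)CCCC
Why: Palladium-catalysed hydrostannation is a syn addition and the alkyne is symmetrical, so a single alkenylstannane is formed.

**Step 5**
Reactants: 10 (E)-alkenylstannane; 5 (E)-4-methylocta-3,7-dienal
Product: 12 racemic (2Z,6E)-3-(dimethoxymethyl)-1,1-dimethoxy-7-methylundeca-2,6,10-trien-4-ol, via vinyllithium 11 (not isolated)
Conditions: n-BuLi, THF, −78 °C; 5, −78 °C; H2O
Reagents that add atoms: none
Why: Tin–lithium exchange keeps the alkene geometry, and the α-(dialkoxymethyl)vinyllithium adds 1,2 to the aldehyde at −78 °C faster than it enolises it; the racemic carbinol centre is erased in step 6.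

**Step 6**
Reactants: 12 racemic allylic alcohol
Product: 13 (2E,6E)-3-(dimethoxymethyl)-1,1-dimethoxy-7-methylundeca-2,6,10-trien-4-one (acetal groups cis)
Conditions: Dess–Martin periodinane, CH2Cl2, 0 °C
Reagents that add atoms: none
Why: Dess–Martin oxidation of the allylic alcohol spares the acetals and does not isomerise the skipped C3=C4 alkene.

**Step 7**
Reactants: 14 4,4-dimethoxybut-1-yne
Product: 16 5,5-dimethoxypent-2-yne, via lithium acetylide 15 (not isolated)
Conditions: n-BuLi, THF, −78 °C; MeI, −78 °C to rt
Reagents that add atoms: iodomethane, CI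
Why: SN2 methylation of the lithium acetylide installs the carbon that becomes the C10 methyl group.

**Step 8**
Reactants: 16 5,5-dimethoxypent-2-yne; 13 enone
Product: 19 (R)-tertiary carbinol whose C1 bears OH plus the (E)-3-methylhepta-2,6-dienyl arm plus the (E)-5,5-dimethoxypent-2-en-2-yl arm plus the (Z)-1,1,4,4-tetramethoxybut-2-en-2-yl arm, via alkenylzirconocene 17 (not isolated), via alkenyl(methyl)zinc 18 (not isolated)
Conditions: Cp2ZrHCl (1.2 equiv), CH2Cl2, rt; Me2Zn, toluene, −78 °C; Ti(Oi-Pr)4 (1.2 equiv), trans-cyclohexane-1,2-diamine bis(hydroxycamphorsulfonamide) ligand (10 mol %, enantiomer chosen for Re-face attack), 13, rt; H2O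
Reagents that add atoms: none
Why: Syn hydrozirconation puts Zr on the methyl-bearing carbon (E alkenyl); Zr-to-Zn exchange and titanium/bis(sulfonamide) diol-catalysed asymmetric 1,2-alkenylation of the ketone then attack the Re face, because the catalyst tells the CH2 arm from the α-branched alkenyl arm, and this sets (R)-C1.

**Step 9**
Reactants: 19 (R)-tertiary carbinol
Product: 20 trimethylsilyl ether of 19
Conditions: N-(trimethylsilyl)imidazole (3 equiv), CH2Cl2, 35 °C
Reagents that add atoms: N-(trimethylsilyl)imidazole, C[Si](C)(C)n1ccnc1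
Why: Acid-free O-silylation leaves the acetals alone, blocks 5-endo chloroetherification by the homoallylic oxygen in step 10 and keeps the oxygen push needed for the shift.

**Step 10**
Reactants: 20 silyl ether
Product: 23 (2S,3R,4S,5S)-4-(but-3-en-1-yl)-5-chloro-3-(2,2-dimethoxyethyl)-2,4-dimethyl-2-[(Z)-1,1,4,4-tetramethoxybut-2-en-2-yl]cyclohexan-1-one, via chloriranium ion 21 (not isolated), via C10 carbocation 22 (not isolated)
Conditions: NCS (1.05 equiv), Ph3P=S (10 mol %), 2,6-di-tert-butylpyridine (20 mol %), CH2Cl2/(CF3)2CHOH 4:1, −40 °C; aq. NaHCO3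
Reagents that add atoms: N-chlorosuccinimide, O=C1CCC(=O)N1Cl
Why: Proposed new method: Lewis-base-activated NCS transfers Cl+ to the most electron-rich and least hindered alkene C3=C4 (the vinyl group, the carbinol-flanked C5=C10 alkene and the bis-acetal alkene are poorer donors); the E C5=C10 alkene opens the chloriranium ion anti at C4 through a chair in which allylic 1,2-strain with the C10 methyl group puts the small OSiMe3 group in the alkene plane and the alkenyl arm axial, so that arm lines up with the empty orbital at C10 and migrates from C1 to C10 anti to the new C4–C5 bond while the silyloxy group collapses to the ketone, which relays (R)-C1 into 3β-Cl, 4α-butenyl, 5α-H and 10β-CH3 in one operation; the closest known reactions are haliranium-induced polyene cyclisations in HFIP and halogenation/semipinacol rearrangements of allylic alcohols, which have not yet been merged.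

**Step 11**
Reactants: 23 β-chloro ketone
Product: 24 (1S,2S,3R,4S,5S)-4-(but-3-en-1-yl)-5-chloro-3-(2,2-dimethoxyethyl)-2,4-dimethyl-2-[(Z)-1,1,4,4-tetramethoxybut-2-en-2-yl]cyclohexan-1-ol
Conditions: LiBH(s-Bu)3, THF, −78 °C; H2O
Reagents that add atoms: none
Why: The bulky borohydride attacks along the equatorial trajectory (as with 4,4-dimethyl-3-keto terpenoids) and gives the axial 1α-alcohol, and at −78 °C reduction outruns loss of HCl from the β-chloro ketone.

**Step 12**
Reactants: 24 vinyl alcohol; 25 2-methylbut-2-ene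
Product: 26 (1S,2S,3R,4S,5S)-5-chloro-3-(2,2-dimethoxyethyl)-2,4-dimethyl-4-(4-methylpent-3-en-1-yl)-2-[(Z)-1,1,4,4-tetramethoxybut-2-en-2-yl]cyclohexan-1-ol
Conditions: second-generation Hoveyda–Grubbs catalyst (5 mol %), 25/CH2Cl2 1:1, 40 °C, sealed tube
Reagents that add atoms: none
Why: In olefin cross metathesis only the monosubstituted vinyl group is reactive (the hindered bis-acetal trisubstituted alkene is inert), and it is capped as the isopropylidene end of the side chain.

**Step 13**
Reactants: 26 tris-acetal
Product: 27 (Z)-2-[(1S,2R,3S,4S,6S)-4-chloro-6-hydroxy-1,3-dimethyl-3-(4-methylpent-3-en-1-yl)-2-(2-oxoethyl)cyclohexyl]but-2-enedial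
Conditions: Amberlyst-15, acetone/H2O 10:1, 0 °C to rt, used crude
Reagents that add atoms: water, O
Why: Mild acid-catalysed acetal hydrolysis frees all three aldehydes without any oxidant, so the free 1α-OH, the chloride and the trisubstituted alkene are untouched.

**Step 14**
Reactants: 27 hydroxy ene-dial aldehyde
Product: 29 (1R,4aR,5S,6S,8S,8aS)-6-chloro-8-hydroxy-5,8a-dimethyl-5-(4-methylpent-3-en-1-yl)-1,4,4a,5,6,7,8,8a-octahydronaphthalene-1,2-dicarbaldehyde, via formyl-stabilised ylide 28 (not isolated)
Conditions: PPh3 (1.1 equiv), PhOH (10 mol %), toluene (0.005 M), rt to 45 °C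
Reagents that add atoms: none
Why: Proposed new method: PPh3 adds to the unhindered β-carbon C8 of the ene-dial, the enolate is protonated at C9 from the face turned toward C1 (the other face is covered by C5 and its side chain, and the 1α-OH can relay the proton) to give 9α-H, proton loss from C8 gives the formyl-stabilised ylide, and this closes ring B on the C7 aldehyde by intramolecular Wittig reaction under non-basic conditions that do not epimerise C9; the closest known reaction is the phosphine-mediated Michael/proton-shift/Wittig olefination of maleates, maleimides and ene-diones with aldehydes, not yet shown for an ene-dial or for such a ring closure.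

**Compound list**
1 | hex-5-en-1-yne | C#CCCC=C | starting material
2 | oxirane | C1CO1 | starting material
3 | (E)-dimethyl(2-methylhexa-1,5-dien-1-yl)alane | C=CCC/C(C)=C/[Al](C)C | intermediate
4 | (E)-4-methylocta-3,7-dien-1-ol | C=CCC/C(C)=C/CCO | intermediate
5 | (E)-4-methylocta-3,7-dienal | C=CCC/C(C)=C/CC=O | intermediate
6 | 3,3-dimethoxyprop-1-yne | C#CC(OC)OC | starting material
7 | trimethyl orthoformate | COC(OC)OC | starting material
8 | (3,3-dimethoxyprop-1-yn-1-yl)magnesium bromide | Br[Mg]C#CC(OC)OC | intermediate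
9 | 1,1,4,4-tetramethoxybut-2-yne | COC(OC)C#CC(OC)OC | intermediate
10 | (E)-tributyl(1,1,4,4-tetramethoxybut-2-en-2-yl)stannane | CCCC[Sn](CCCC)(CCCC)/C(C(OC)OC)=C/C(OC)OC | intermediate
11 | (Z)-(1,1,4,4-tetramethoxybut-2-en-2-yl)lithium | [Li]/C(C(OC)OC)=C/C(OC)OC | intermediate
12 | racemic (2Z,6E)-3-(dimethoxymethyl)-1,1-dimethoxy-7-methylundeca-2,6,10-trien-4-ol | C=CCC/C(C)=C/CC(O)/C(C(OC)OC)=C/C(OC)OC | intermediate
13 | (2E,6E)-3-(dimethoxymethyl)-1,1-dimethoxy-7-methylundeca-2,6,10-trien-4-one | C=CCC/C(C)=C/CC(=O)/C(C(OC)OC)=C/C(OC)OC | intermediate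
14 | 4,4-dimethoxybut-1-yne | C#CCC(OC)OC | starting material
15 | (4,4-dimethoxybut-1-yn-1-yl)lithium | [Li]C#CCC(OC)OC | intermediate
16 | 5,5-dimethoxypent-2-yne | CC#CCC(OC)OC | intermediate
17 | (E)-chloro(5,5-dimethoxypent-2-en-2-yl)zirconocene | Cl[Zr](C1C=CC=C1)(C1C=CC=C1)/C(C)=C/CC(OC)OC | intermediate
18 | (E)-(5,5-dimethoxypent-2-en-2-yl)(methyl)zinc | C[Zn]/C(C)=C/CC(OC)OC | intermediate
19 | (R)-tertiary carbinol (three arms as in step 8) | C=CCC/C(C)=C/C[C@](O)(/C(C(OC)OC)=C/C(OC)OC)/C(C)=C/CC(OC)OC | intermediate
20 | trimethylsilyl ether of 19 | C=CCC/C(C)=C/C[C@](O[Si](C)(C)C)(/C(C(OC)OC)=C/C(OC)OC)/C(C)=C/CC(OC)OC | intermediate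
21 | C3/C4 chloriranium ion of 20 | C=CCC[C@]1(C)[Cl+][C@H]1C[C@](O[Si](C)(C)C)(/C(C(OC)OC)=C/C(OC)OC)/C(C)=C/CC(OC)OC | intermediate
22 | ring A C10 carbocation (alkenyl arm axial on C1) | C=CCC[C@]1(C)[C@@H](Cl)C[C@](O[Si](C)(C)C)(/C(C(OC)OC)=C/C(OC)OC)[C+](C)[C@H]1CC(OC)OC | intermediate
23 | (2S,3R,4S,5S)-β-chloro ketone of step 10 | C=CCC[C@]1(C)[C@@H](Cl)CC(=O)[C@](C)(/C(C(OC)OC)=C/C(OC)OC)[C@H]1CC(OC)OC | intermediate
24 | (1S,2S,3R,4S,5S)-1α-alcohol of step 11 | C=CCC[C@]1(C)[C@@H](Cl)C[C@H](O)[C@](C)(/C(C(OC)OC)=C/C(OC)OC)[C@H]1CC(OC)OC | intermediate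
25 | 2-methylbut-2-ene | CC=C(C)C | starting material
26 | (1S,2S,3R,4S,5S)-homoprenyl tris-acetal of step 12 | CC(C)=CCC[C@]1(C)[C@@H](Cl)C[C@H](O)[C@](C)(/C(C(OC)OC)=C/C(OC)OC)[C@H]1CC(OC)OC | intermediate
27 | hydroxy ene-dial aldehyde of step 13 | CC(C)=CCC[C@]1(C)[C@@H](Cl)C[C@H](O)[C@](C)(/C(C=O)=C/C=O)[C@H]1CC=O | intermediate
28 | C8 triphenylphosphonium ylide with 9α-H | CC(C)=CCC[C@]1(C)[C@@H](Cl)C[C@H](O)[C@](C)([C@@H](C=O)C(C=O)=P(c2ccccc2)(c2ccccc2)c2ccccc2)[C@H]1CC=O | intermediate
29 | CNP0155449.1 (name as in step 14) | CC(C)=CCC[C@]1(C)[C@@H](Cl)C[C@H](O)[C@]2(C)[C@@H](C=O)C(C=O)=CC[C@@H]12 | target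

**Step count**
- Total steps: 14.
- Longest linear sequence: 11 steps (1, 2, 5, 6, 8, 9, 10, 11, 12, 13, 14).

**The three steps most likely to fail**

1. Step 10 (new cascade).
   - Risks: chlorination of another alkene, capture of the C10 cation by an acetal oxygen, or proton loss instead of the shift.
   - Fallback: run the two events as separate known reactions, setting out from 20. The known N-chlorosuccinimide/morpholinium salt haliranium cyclisation in HFIP, ended by proton loss from the C10 methyl group, gives the ring A exocyclic-methylene silyl ether F1. In a second flask a catalytic strong acid (Tf2NH, 5 mol %, CH2Cl2, −78 °C) reprotonates the 1,1-disubstituted alkene. With no base present, the known acid-promoted semipinacol rearrangement of the allylic silyl ether is then the only irreversible exit. This returns to the route at 23.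

2. Step 14 (new ring closure).
   - Risks: poor facial selectivity of the C9 protonation, or simple phosphine/water reduction of the ene-dial.
   - Fallback: set out from 27. Known conjugate reduction of the ene-dial with Zn/AcOH gives the saturated trialdehyde F2 as a C9 epimer mixture. The known dibenzylammonium trifluoroacetate-catalysed intramolecular aldol condensation (C8 onto the C7 aldehyde) then closes ring B. The 9-epimer and any regioisomer are removed by chromatography, and the sequence returns at 29.

3. Step 8 (asymmetric alkenylation of a hindered, enolisable enone with a trisubstituted alkenylzinc).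
   - Fallback: known lithiation–borylation chemistry, setting out from 13 and 16.
   - Oxazaborolidine-catalysed borane reduction of 13 gives the (S)-allylic alcohol F3, and i-Pr2NCOCl converts it into the carbamate F4.
   - Cp2ZrHCl-catalysed hydroboration of 16 with pinacolborane gives the alkenylboronic ester F5.
   - Deprotonation of F4 with s-BuLi/TMEDA at −78 °C, capture by F5 with retention and the 1,2-metallate shift with loss of the carbamate give the tertiary boronic ester F6.
   - NaOH/H2O2 oxidation with retention returns to the route at 19.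

**Further compounds**
F1 | step 10 | ring A exocyclic-methylene silyl ether (C10=CH2, C1 still bearing OSiMe3 and the alkenyl arm) | C=CCC[C@]1(C)[C@@H](Cl)C[C@](O[Si](C)(C)C)(/C(C(OC)OC)=C/C(OC)OC)C(=C)[C@H]1CC(OC)OC
F2 | step 14 | saturated trialdehyde (C9 epimer mixture) | CC(C)=CCC[C@]1(C)[C@@H](Cl)C[C@H](O)[C@](C)(C(C=O)CC=O)[C@H]1CC=O
F3 | step 8 | (S)-enantiomer of allylic alcohol 12 | C=CCC/C(C)=C/C[C@H](O)/C(C(OC)OC)=C/C(OC)OC
F4 | step 8 | (S)-N,N-diisopropylcarbamate of F3 | C=CCC/C(C)=C/C[C@H](OC(=O)N(C(C)C)C(C)C)/C(C(OC)OC)=C/C(OC)OC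
F5 | step 8 | (Z)-2-(5,5-dimethoxypent-2-en-2-yl)-4,4,5,5-tetramethyl-1,3,2-dioxaborolane | CC1(C)OB(/C(C)=C/CC(OC)OC)OC1(C)C
F6 | step 8 | tertiary pinacol boronic ester (boron in the place of the OH of 19) | C=CCC/C(C)=C/C[C@](B1OC(C)(C)C(C)(C)O1)(/C(C(OC)OC)=C/C(OC)OC)/C(C)=C/CC(OC)OC
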